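**Strategy.** The target, (R)-1-(3,5-dihydroxyphenyl)tridecan-2-yl acetate, is cut in its saturated side chain between C4 and C5 (tridecane numbering; C1 benzylic, C2 the acetoxy stereocentre). Because C4 lies two carbons from the oxygen-bearing C2, this bond can be made as a transient C4=C5 alkene. Cross-metathesis of an (R)-homoallylic acetate, carrying the benzene ring as its bis(benzyl ether), with dec-1-ene joins the C1–C4 aryl half to the C5–C13 chain in one operation; alkene geometry is irrelevant. The precursor should come in one pot from an aryl Grignard reagent and (R)-2-allyloxirane, which supplies C2 with its configuration. A single hydrogenation then saturates C4=C5 and frees both phenols.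

Key step: step 2

Assumption: 1,3-bis(benzyloxy)-5-bromobenzene (1) and (R)-2-allyloxirane (2, single enantiomer) are taken as catalogue compounds.

Step 1
Reactants: 1 1,3-bis(benzyloxy)-5-bromobenzene; 2 (R)-2-allyloxirane
Product: 5 (R)-1-[3,5-bis(benzyloxy)phenyl]pent-4-en-2-yl acetate, via 3,5-bis(benzyloxy)phenylmagnesium bromide 3 (not isolated), via bromomagnesium alkoxide 4 (not isolated)
Conditions: Mg, I2 (cat.), THF, 50 °C; then CuI (10 mol %), 2, −30 → 0 °C; then Ac2O, DMAP (cat.), 0 °C → rt; aq. NH4Cl
Reagents that add atoms: acetic anhydride, CC(=O)OC(C)=O; magnesium, [Mg] (kept only in the non-isolated intermediates 3 and 4)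
Why: Magnesium insertion gives the aryl Grignard reagent 3, whose copper-catalysed SN2 ring opening of the terminal epoxide should occur at the unsubstituted CH2, so that the untouched stereocentre of (R)-2 becomes the (R)-alkoxide 4, which Ac2O/DMAP acylates in situ (Grignard formation, Cu-catalysed epoxide opening, O-acylation).

Step 2
Reactants: 5 (R)-1-[3,5-bis(benzyloxy)phenyl]pent-4-en-2-yl acetate; 6 dec-1-ene
Product: 7 (R,E)-1-[3,5-bis(benzyloxy)phenyl]tridec-4-en-2-yl acetate
Conditions: Grubbs II (5 mol %), 6 (4 equiv), 1,4-benzoquinone (10 mol %), CH2Cl2, 40 °C, Ar sparge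
Reagents that add atoms: none
Why: Olefin cross-metathesis by the Chauvin mechanism: Ru alkylidenes undergo [2+2] cycloaddition and cycloreversion through ruthenacyclobutanes with the terminal alkenes of 5 and 6, ejecting ethylene and forming the C4=C5 bond. The closest known reaction type is Grubbs-II cross-metathesis of a homoallylic ester with a simple 1-alkene, both type I olefins. No ring is closed and no stereocentre is created; the C2 stereocentre is two atoms from the reacting alkene and is not touched, and the E/Z ratio is irrelevant because step 3 saturates the alkene. The selectivity needed is cross- over homo-coupling and the absence of double-bond migration, which would alter the chain length; the excess of cheap 6 with loss of ethylene should secure the former, since the homodimer of 5 re-enters the cycle by secondary metathesis, and 1,4-benzoquinone as a Ru–H scavenger should secure the latter. The homoallylic rather than allylic position of the acetate leaves the alkene of 5 unhindered and non-chelating, and the benzyl ethers and the ester are inert to the catalyst.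

Step 3
Reactants: 7 (R,E)-1-[3,5-bis(benzyloxy)phenyl]tridec-4-en-2-yl acetate
Product: 8 (R)-1-(3,5-dihydroxyphenyl)tridecan-2-yl acetate
Conditions: H2 (1 atm), 10 % Pd/C, EtOAc–EtOH, rt
Reagents that add atoms: none
Why: Heterogeneous palladium-catalysed hydrogenation should saturate the C4=C5 alkene of either geometry and hydrogenolyse both aryl benzyl ethers, while the secondary acetate, which is homobenzylic and not benzylic, and the C2 stereocentre stay untouched (catalytic hydrogenation with O-debenzylation).

**Compound list**

1 | 1,3-bis(benzyloxy)-5-bromobenzene | Brc1cc(OCc2ccccc2)cc(OCc2ccccc2)c1 | starting material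
2 | (R)-2-allyloxirane [(2R)-2-(prop-2-en-1-yl)oxirane] | C=CC[C@@H]1CO1 | starting material
3 | 3,5-bis(benzyloxy)phenylmagnesium bromide | Br[Mg]c1cc(OCc2ccccc2)cc(OCc2ccccc2)c1 | intermediate
4 | bromomagnesium (R)-1-[3,5-bis(benzyloxy)phenyl]pent-4-en-2-olate | C=CC[C@H](Cc1cc(OCc2ccccc2)cc(OCc2ccccc2)c1)O[Mg]Br | intermediate
5 | (R)-1-[3,5-bis(benzyloxy)phenyl]pent-4-en-2-yl acetate | C=CC[C@H](Cc1cc(OCc2ccccc2)cc(OCc2ccccc2)c1)OC(C)=O | intermediate
6 | dec-1-ene | C=CCCCCCCCC | starting material
7 | (R,E)-1-[3,5-bis(benzyloxy)phenyl]tridec-4-en-2-yl acetate (drawn as the expected major E isomer; any Z isomer converges in step 3) | CCCCCCCC/C=C/C[C@H](Cc1cc(OCc2ccccc2)cc(OCc2ccccc2)c1)OC(C)=O | intermediate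
8 | (R)-1-(3,5-dihydroxyphenyl)tridecan-2-yl acetate | CCCCCCCCCCC[C@H](Cc1cc(O)cc(O)c1)OC(C)=O | target

**Count.** Total steps: 3. Longest linear sequence: 3 steps (1 → 5 → 7 → 8).

**Steps most likely to fail**

Step 2. Homodimerisation may outrun cross-coupling. Ruthenium hydride species may also migrate the double bond of 6 or of the product before metathesis, which would deliver chain-length homologues that can no longer be separated after hydrogenation. The fallback sets out from 5 and returns to the route at 8, forming the same C4–C5 bond by olefination. Lemieux–Johnson cleavage of 5 (OsO4 cat., NaIO4, 2,6-lutidine, dioxane–water) should give the aldehyde (S)-1-[3,5-bis(benzyloxy)phenyl]-4-oxobutan-2-yl acetate F1. The ylide nonylidene(triphenyl)phosphorane F2 is generated from nonyltriphenylphosphonium bromide with NaHMDS in THF. A salt-free Wittig reaction of F1 with F2 at −78 °C should give (R,Z)-1-[3,5-bis(benzyloxy)phenyl]tridec-4-en-2-yl acetate F3. Hydrogenation of F3 under the conditions of step 3 then gives 8.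

Step 1. Magnesium bromide may open the volatile epoxide to a bromohydrin in competition with the copper-catalysed arylation, and the in-situ acylation may stop short, leaving alcohol and acetate together. The fallback sets out from 3 (generated from 1 as in step 1) and returns at 5, reversing the order of the two epoxide openings on a different chiral C3 unit. Addition of 3 to (S)-epichlorohydrin (CuI cat., THF, −30 °C) should give (S)-1-[3,5-bis(benzyloxy)phenyl]-3-chloropropan-2-ol F4. NaOH in THF–water closes this to (S)-2-[3,5-bis(benzyloxy)benzyl]oxirane F5. Vinylmagnesium bromide with CuI opens F5 at its CH2 to give the isolated alcohol (R)-1-[3,5-bis(benzyloxy)phenyl]pent-4-en-2-ol F6. A separate acetylation (Ac2O, pyridine, DMAP) gives 5.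

Step 3. On palladium the alkene may migrate towards C3=C4 before it is saturated; the acetate would then be allylic and open to C–O hydrogenolysis, and debenzylation may also stall. The fallback sets out from 7 and returns at 8, separating the two tasks. Metal-free diimide reduction (p-toluenesulfonyl hydrazide, NaOAc, DME–water, reflux) should give (R)-1-[3,5-bis(benzyloxy)phenyl]tridecan-2-yl acetate F7. With no alkene left, hydrogenolysis of F7 (H2, Pd/C, EtOAc–EtOH) gives 8.

Further compounds
F1 | step 2 | (S)-1-[3,5-bis(benzyloxy)phenyl]-4-oxobutan-2-yl acetate | O=CC[C@H](Cc1cc(OCc2ccccc2)cc(OCc2ccccc2)c1)OC(C)=O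
F2 | step 2 | nonylidene(triphenyl)phosphorane | CCCCCCCCC=P(c1ccccc1)(c1ccccc1)c1ccccc1
F3 | step 2 | (R,Z)-1-[3,5-bis(benzyloxy)phenyl]tridec-4-en-2-yl acetate | CCCCCCCC/C=C\C[C@H](Cc1cc(OCc2ccccc2)cc(OCc2ccccc2)c1)OC(C)=O
F4 | step 1 | (S)-1-[3,5-bis(benzyloxy)phenyl]-3-chloropropan-2-ol | ClC[C@H](Cc1cc(OCc2ccccc2)cc(OCc2ccccc2)c1)O
F5 | step 1 | (S)-2-[3,5-bis(benzyloxy)benzyl]oxirane | C1[C@H](Cc2cc(OCc3ccccc3)cc(OCc3ccccc3)c2)O1
F6 | step 1 | (R)-1-[3,5-bis(benzyloxy)phenyl]pent-4-en-2-ol | C=CC[C@H](Cc1cc(OCc2ccccc2)cc(OCc2ccccc2)c1)O
F7 | step 3 | (R)-1-[3,5-bis(benzyloxy)phenyl]tridecan-2-yl acetate | CCCCCCCCCCC[C@H](Cc1cc(OCc2ccccc2)cc(OCc2ccccc2)c1)OC(C)=O
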